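**Retrosynthetic overview**
1. The C15–quinone bond is made last. Unprotected 2,5-dihydroxybenzoquinone is reductively alkylated with the neopentyl aldehyde 14 and then O-methylated at one site, so no benzyl halide, aryl-metal or CAN step is needed.
2. C4=CH2 comes from a C4 ketone. The angular C5 methyl is added late by Stork reductive methylation of the Δ5(6)-4-enone 11. The axial 9β-methyl blocks the β face, so the methyl enters α and gives the cis-decalin.
3. Key step: ring B is built onto ring A by an exo-selective, auxiliary-controlled Diels–Alder reaction of the 2-vinylcyclohexenone ketal 5 with N-tigloyl oxazolidinone 8. This sets C8, quaternary C9 and C10 in one operation.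
4. Diene 5 comes from cyclohexenone by bromination, ketalisation and Suzuki vinylation.
5. Ring order: A (purchased carbocycle), then B (Diels–Alder), then the quinone (purchased ring, attached intact).

Assumption and numbering: the SMILES decodes to the cis-fused decalin (5-epi-ilimaquinone type), (5R,8S,9R,10S), with 5-Me α, H-10 α, 9-Me β, 9-CH2-quinone α and 8-Me β. Terpenoid numbering is used: C4 bears the =CH2 (C11) and C15 is the CH2 linking C9 to the quinone.

**Step 1**
Reactants: 1 cyclohex-2-en-1-one
Product: 2 2-bromocyclohex-2-en-1-one
Conditions: Br2, CH2Cl2, 0 °C; then Et3N, 0 °C → rt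
Reagents that add atoms: bromine, BrBr
Why: Bromination–dehydrobromination places Br regiospecifically on the α-carbon (future C5), and no stereocentre is formed.

**Step 2**
Reactants: 2
Product: 3 6-bromo-1,4-dioxaspiro[4.5]dec-6-ene
Conditions: HOCH2CH2OH, p-TsOH (cat.), benzene, Dean–Stark reflux
Reagents that add atoms: ethylene glycol, OCCO
Why: Acid-catalysed ketalisation with azeotropic water removal works because the electron-poor bromoalkene does not migrate, and it turns the enone into a non-electron-poor diene precursor.

**Step 3**
Reactants: 3; 4 potassium vinyltrifluoroborate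
Product: 5 6-ethenyl-1,4-dioxaspiro[4.5]dec-6-ene (diene C7=C6–C5=C10, ketal at C4)
Conditions: PdCl2(dppf)·CH2Cl2 (3 mol %), Et3N, n-PrOH, 90 °C
Reagents that add atoms: none beyond the numbered reactants
Why: Suzuki–Miyaura vinylation of an alkenyl bromide runs under basic conditions that leave the ketal untouched.

**Step 4**
Reactants: 6 (4S)-4-benzyl-1,3-oxazolidin-2-one; 7 tigloyl chloride [(E)-2-methylbut-2-enoyl chloride]
Product: 8 (4S)-4-benzyl-3-[(E)-2-methylbut-2-enoyl]-1,3-oxazolidin-2-one
Conditions: n-BuLi, THF, −78 °C; then 7, −78 → 0 °C
Reagents that add atoms: none beyond the numbered reactants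
Why: N-acylation of the lithiated Evans auxiliary proceeds with retention of the E-alkene geometry.

**Step 5 (key step)**
Reactants: 5; 8
Product: 9, the Diels–Alder adduct. It is (4S)-4-benzyl-3-{[(4'aR,5'R,6'S)-5',6'-dimethyl-3',4',4'a,5',6',7'-hexahydro-2'H-spiro[1,3-dioxolane-2,1'-naphthalen]-5'-yl]carbonyl}-1,3-oxazolidin-2-one. It has a Δ5(6) alkene, H-10 α, the C9 acyl α, 9-Me β and 8-Me β.
Conditions: 8 + Me2AlCl (1.5 equiv), CH2Cl2, −78 °C; then 5 (1.5 equiv), −78 → −30 °C
Reagents that add atoms: none beyond the numbered reactants
Why: This is a Lewis-acid-promoted, auxiliary-controlled exo Diels–Alder reaction in which "ortho" regiochemistry joins the substituted diene terminus C10 to the acyl-bearing C9, suprafacial addition to the E-tigloyl unit makes 8-Me and 9-Me cis, the C4 ketal next to C5 acts like a gem-dialkyl group and forces the bulky Al-chelated acyl exo so that H-10 ends up cis to C15, and the benzyl group of the chelated s-cis (S)-imide shields the C9-Re face so the diene adds to C9-Si.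

**Step 6**
Reactants: 9
Product: 10 [(4'aS,5'R,6'S)-5',6'-dimethyl-3',4',4'a,5',6',7'-hexahydro-2'H-spiro[1,3-dioxolane-2,1'-naphthalen]-5'-yl]methanol
Conditions: LiBH4, MeOH (2 equiv), Et2O, 0 °C → rt; basic work-up (auxiliary 6 recovered)
Reagents that add atoms: none
Why: Reductive cleavage of the N-acyl oxazolidinone occurs at the more electrophilic exocyclic imide carbonyl, and the ketal, the alkene and all stereocentres are unaffected.

**Step 7**
Reactants: 10
Product: 11 (4aS,5R,6S)-5-(hydroxymethyl)-5,6-dimethyl-3,4,4a,5,6,7-hexahydronaphthalen-1(2H)-one (s-cis enone C4(=O)–C5=C6)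
Conditions: PPTS (cat.), acetone/H2O, 40 °C
Reagents that add atoms: water, O
Why: Mild hydrolysis of the allylic ketal reveals an alkene that is already conjugated, and because C10–H is attached to the enone α-carbon and is not acidified, the ring-fusion centre is not scrambled.

**Step 8**
Reactants: 11
Product: 12 (4aS,5R,6S,8aR)-5-(hydroxymethyl)-5,6,8a-trimethyloctahydronaphthalen-1(2H)-one (cis-decalone, with new 5-Me α, cis to H-10)
Conditions: Li (6 equiv), NH3(l)/THF, −78 → −33 °C; isoprene; MeI (5 equiv), −78 → −33 °C; NH4Cl
Reagents that add atoms: iodomethane, CI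
Why: In this Stork reductive alkylation the dissolving metal gives the tetrasubstituted C4=C5 lithium enolate regiospecifically (C6 is protonated by the substrate OH, and the lithium alkoxide is inert to MeI at this temperature), and because ring B is locked in the chair with the 9β-methyl axial and syn to the β lobe of C5, MeI attacks from the α face, reinforcing the usual cis preference of angular methylation of 1-decalone enolates.

**Step 9**
Reactants: 12
Product: 13 [(1R,2S,4aR,8aR)-1,2,4a-trimethyl-5-methylidenedecahydronaphthalen-1-yl]methanol
Conditions: Ph3PCH3Br (5 equiv), KOt-Bu (4.8 equiv), toluene, 90 °C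
Reagents that add atoms: methyltriphenylphosphonium bromide, C[P+](c1ccccc1)(c1ccccc1)c1ccccc1.[Br-]
Why: Wittig methylenation with excess non-stabilised ylide at elevated temperature overcomes the hindrance next to quaternary C5, the free OH only consumes one equivalent of base, and the sole enolisable position (C3) is not stereogenic.

**Step 10**
Reactants: 13
Product: 14 (1R,2S,4aR,8aR)-1,2,4a-trimethyl-5-methylidenedecahydronaphthalene-1-carbaldehyde
Conditions: Dess–Martin periodinane, NaHCO3, CH2Cl2, 0 °C → rt
Reagents that add atoms: none
Why: Dess–Martin oxidation of the neopentyl primary alcohol gives a non-enolisable aldehyde, and the 1,1-disubstituted alkene is inert.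

**Step 11**
Reactants: 14; 15 2,5-dihydroxy-1,4-benzoquinone (3 equiv)
Product: 16 2,5-dihydroxy-3-{[(1R,2S,4aR,8aS)-1,2,4a-trimethyl-5-methylidenedecahydronaphthalen-1-yl]methyl}cyclohexa-2,5-diene-1,4-dione
Conditions: Hantzsch ester (1.5 equiv), L-proline (30 mol %), EtOH/CH2Cl2, 45 °C; air work-up
Reagents that add atoms: none beyond the numbered reactants (the Hantzsch ester gives only H; the aldehyde O leaves as water)
Why: Proposed new method: proline-iminium Knoevenagel condensation at the nucleophilic C3–H of the vinylogous acid gives an alkylidene (o-quinone-methide-type) intermediate that is reduced irreversibly at C15 by hydride transfer from the Hantzsch ester; the closest known reaction is the three-component reductive alkylation of lawsone and 2,5-dihydroxybenzoquinone with linear and α-branched aldehydes, and the untested part is the α-quaternary aldehyde, which cannot enolise or self-condense, so the slow condensation should be drained by the irreversible reduction while excess 15 suppresses double alkylation, and no stereocentre is touched.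

**Step 12**
Reactants: 16
Product: 17, the target, 2-hydroxy-5-methoxy-3-{[(1R,2S,4aR,8aS)-1,2,4a-trimethyl-5-methylidenedecahydronaphthalen-1-yl]methyl}cyclohexa-2,5-diene-1,4-dione
Conditions: TMSCHN2 (1.0 equiv, slow addition), toluene/MeOH 4:1, −20 → 0 °C
Reagents that add atoms: (trimethylsilyl)diazomethane, C[Si](C)(C)C=[N+]=[N-]
Why: Site-selective O-methylation occurs at the more acidic, unhindered vinylogous-acid OH next to the ring C–H, because the other OH is flanked by the neopentyl CH2 and made less acidic by the alkyl donor, and the neutral conditions spare the acid-labile exocyclic alkene.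

**Compound list**
1 | cyclohex-2-en-1-one | O=C1C=CCCC1 | starting material
2 | 2-bromocyclohex-2-en-1-one | O=C1C(Br)=CCCC1 | intermediate
3 | 6-bromo-1,4-dioxaspiro[4.5]dec-6-ene | BrC1=CCCCC12OCCO2 | intermediate
4 | potassium vinyltrifluoroborate | C=C[B-](F)(F)F.[K+] | starting material
5 | 6-ethenyl-1,4-dioxaspiro[4.5]dec-6-ene | C=CC1=CCCCC12OCCO2 | intermediate
6 | (4S)-4-benzyl-1,3-oxazolidin-2-one | O=C1N[C@@H](Cc2ccccc2)CO1 | starting material
7 | tigloyl chloride | C/C=C(\C)C(=O)Cl | starting material
8 | (4S)-4-benzyl-3-[(E)-2-methylbut-2-enoyl]-1,3-oxazolidin-2-one | C/C=C(\C)C(=O)N1[C@@H](Cc2ccccc2)COC1=O | intermediate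
9 | exo Diels–Alder adduct (imide, C4 ketal, Δ5(6); 8S,9R,10R) | O1CCOC12CCC[C@H]3[C@](C)(C(=O)N4[C@@H](Cc5ccccc5)COC4=O)[C@@H](C)CC=C23 | intermediate
10 | ketal alcohol (8S,9R,10S) | O1CCOC12CCC[C@H]3[C@](C)(CO)[C@@H](C)CC=C23 | intermediate
11 | hydroxy enone (8S,9R,10S) | O=C1CCC[C@H]2[C@](C)(CO)[C@@H](C)CC=C12 | intermediate
12 | cis-5-methyl hydroxy ketone (5R,8S,9R,10S) | O=C1CCC[C@H]2[C@](C)(CO)[C@@H](C)CC[C@@]12C | intermediate
13 | methylidene alcohol (5R,8S,9R,10R) | C=C1CCC[C@H]2[C@](C)(CO)[C@@H](C)CC[C@@]12C | intermediate
14 | methylidene aldehyde (5R,8S,9R,10R) | C=C1CCC[C@H]2[C@](C)(C=O)[C@@H](C)CC[C@@]12C | intermediate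
15 | 2,5-dihydroxy-1,4-benzoquinone | O=C1C=C(O)C(=O)C=C1O | starting material
16 | dihydroxyquinone (O-demethyl target; 5R,8S,9R,10S) | C=C1CCC[C@H]2[C@](C)(CC3=C(O)C(=O)C=C(O)C3=O)[C@@H](C)CC[C@@]12C | intermediate
17 | CID21727418 (5R,8S,9R,10S) | C=C1CCC[C@H]2[C@](C)(CC3=C(O)C(=O)C=C(OC)C3=O)[C@@H](C)CC[C@@]12C | target
F1 | 4-benzyl-3-[(E)-2-methylbut-2-enoyl]-1,3-oxazolidin-2-one (one enantiomer, hand not drawn; made for the step 8 fallback by N-acylation of the chosen auxiliary with 7) | C/C=C(\C)C(=O)N1C(Cc2ccccc2)COC1=O | intermediate

**Totals**
Total steps: 12.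
Longest linear sequence: 11 (1→2→3→5→9→10→11→12→13→14→16→17).

**Three steps most likely to fail**
- **Step 5.** The risks are the exo/endo ratio, the facial sense of the twisted α-methyl imide, and survival of the allylic ketal towards Me2AlCl. Fallback: reverse the cycloaddition partners. Use (R)-(−)-carvone as a chiral 2-methylcyclohexenone (C5=C10 dienophile) with 3-silyloxy-1,3-pentadiene. Addition anti to the isopropenyl group fixes the cis fusion and the 5-Me directly. Then remove the isopropenyl group by ozonolysis followed by Fe(II)/thiol hydrodealkenylation, and build C9 and C8 from the resulting C8 ketone.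
- **Step 11.** The risk is that reductive alkylation fails with the very hindered α-quaternary aldehyde. Fallback: switch polarity. Convert alcohol 13 to the neopentyl iodide and then to the organozinc, which has no β-hydrogens. Couple it by Negishi reaction with 1-bromo-2,3,5,6-tetramethoxybenzene, oxidise with CAN, and selectively hydrolyse the hindered vinylogous ester.
- **Step 8.** The risks are C- versus O-methylation, enolate equilibration and the α/β ratio. Fallback: make ring A last. Run the tigloyl Diels–Alder reaction with imide F1 (auxiliary enantiomer chosen for the target's configuration) on an acyclic 2-silyloxy-3-methyl-1,3-diene carrying a pent-4-ynyl chain at C10. Close ring A by Au(I)-catalysed 6-exo-dig cyclisation of the silyl enol ether onto the alkyne. This can only deliver C4 to the face bearing the tether, which gives the cis fusion, and it creates quaternary C5 and the exocyclic methylene together. Then remove the C6 ketone by Wolff–Kishner reduction.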